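The data were computed from invented constants; the scatter is artificial.

Starting material cannot give product it has not yet lost, so count how far each flask gets before weighing one recipe against the other.

| flask | starting material | temperature | remark | time |
|---|---|---|---|---|
| dusk | 0.051 M | 10 °C | run made earlier |  |
| autumn | 0.16 M | 21 °C | run made earlier |  |
| eta | 0.24 M |  | at 25 °C until 50 h, from then on at 5 °C | 10 d |
| beta | 0.060 M |  | at 5 °C throughout | 10 d |

| run | time / d | product / % | starting material / % |
|---|---|---|---|
| dusk | 1.67 | 8 | 79 |
| dusk | 4.00 | 13 | 63 |
| dusk | 8.00 | 26 | 39 |
| dusk | 20.0 | 41 | 12 |
| autumn | 1.25 | 17 | 45 |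
| autumn | 4.00 | 30 | 13 |
| autumn | 6.00 | 34 | 6 |
| autumn | 10.0 | 38 | 0 |

(each reading ± 1.5 percentage points)

1. the winner by amount of product, in percent of the starting material charged; "neither" if no more than 2 percentage points parts them (eta / beta / neither)
2. how much product is there at the end, in percent of the starting material charged: eta
3. how much product is there at the end, in percent of the starting material charged: beta

- the numbers in the tables scatter with a standard deviation of 1.5 percentage points

Read an apparent first-order constant from the falling starting material of each earlier run, then stretch the ratio of the two over the degrees to each bath of the new flasks: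

dusk 0.103 d⁻¹, autumn 0.424 d⁻¹

at 5 °C: 0.0540 d⁻¹, at 25 °C: 0.710 d⁻¹

Multiply each constant by the time spent at its temperature and add up:

beta 0.540, eta 1.91

Call this sum the turnover count, the number of lifetimes a flask lives through, whose negative exponential is the fraction of the charge left: 58.3% in beta and 14.8% in eta, whose count is larger than beta's.

Then test whether that number is enough. It is not, for the count tells how far a flask goes and not what share of the consumed material arrives as product, the selectivity, which the last readings put at 46.6% for dusk and 38.0% for autumn. Take the dusk share for beta and the autumn share for eta, whose charge lies nearer to it, and multiply by the fraction consumed: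

beta 19.4%, eta 32.4%

My reckoning therefore names eta, by 13 points, well over the margin.

The forecast, reading “a first-order route to product competing with a second-order loss to by-product”, also names eta, with 29% for eta and 22% for beta, figures that differ from mine.

The flasks give 27.1% in eta and 16.7% in beta, so eta wins.

    2 starting material → homo dimer (k = 0.00150 L mol⁻¹ min⁻¹, Ea = 63.0 kJ mol⁻¹)
    starting material ⇌ dormant form (K = 4.20, k = 1.90 × 10⁻⁴ min⁻¹, Ea = 104 kJ mol⁻¹, ΔH = −38.0 kJ mol⁻¹)
    starting material → product, rate k3*[starting material]/(1 + ([starting material]/sat3)) (0.150 M, k = 3.80 × 10⁻⁴ min⁻¹, Ea = 100 kJ mol⁻¹)
    (constants at 25 °C)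

The difference in temperature programme is a part of why beta stays behind eta: beta gives 16.7% as it stands and 46.7% on eta's programme, 30 points more, and that programme carries a count of 1.91 against 0.540. Beta's own count promised 58.3% of the charge left, and the flask still holds 51.3%. Left ten times as long, the same beta has a count of 5.40, which at the dusk selectivity promises 46.4% of product, and after 100 d it holds 44.7%.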